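Its constants are those of an exercise; the result is computed.

**One step.** In a one-step world, starting material meets partner and gives target, so partner, the limiting reagent at 0.0450 M against 0.050 M, caps target at 90.0% of the starting material charged. These flasks have more steps.

| setting | delta | beta | eta | epsilon |
|---|---|---|---|---|
| starting material | 0.050 M | 0.050 M | 0.050 M | 0.050 M |
| partner | 0.0450 M | 0.0450 M | 0.0450 M | 0.0450 M |
| second substrate | 0.0100 M | 0.0100 M | 0.0100 M | 0.0100 M |
| protic impurity | 2.50 mM | 2.50 mM | 2.50 mM | 2.50 mM |
| temperature | 5 °C |  | −15 °C | 25 °C |
| time | 4.0 min | 4.0 min | 4.0 min | 4.0 min |
| remark |  | at 25 °C until 80 s, from then on at −15 °C |  |  |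

    partner → decomposed reagent (k1 = 0.12 s⁻¹, Ea1 = 73.0 kJ mol⁻¹)
    starting material + second substrate → cross product (k2 = 11 M⁻¹ s⁻¹, Ea2 = 44.0 kJ mol⁻¹)
    second substrate + protic impurity → quenched substrate (k3 = 20 M⁻¹ s⁻¹, Ea3 = 51.0 kJ mol⁻¹)
    second substrate + partner → second product (k4 = 0.32 M⁻¹ s⁻¹, Ea4 = 55.0 kJ mol⁻¹)
    starting material + partner → target (k5 = 3.0 M⁻¹ s⁻¹, Ea5 = 50.0 kJ mol⁻¹)
    (constants at 25 °C)

- the list of constants is for 25 °C, to be carried to other temperatures by the activation energies

- the flask with the highest amount of target, in percent of the starting material charged ("all alike" if they lie within 1.5 percentage points) (delta / beta / eta / epsilon / all alike)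
- final target, as a percentage of the starting material charged, in delta
- final target, as a percentage of the starting material charged, in beta
- final target, as a percentage of the starting material charged, in eta
- final target, as a percentage of the starting material charged, in epsilon

**Partner's balance.** Add decomposition and write the balance of partner: at each moment it goes to target at the main step's rate constant times the starting material present, and to decomposed reagent at its own first-order constant. Their ratio gives the split concentration, 0.0400 M at 25 °C: the amount of starting material at which partner divides equally between target and decomposition. The share reaching target is therefore starting material over starting material plus split concentration. That share falls during the run, so I take a first guess from the opening share and read the share midway, at 0.0375 M. Decomposition then cuts target to 43.5%.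

**Second substrate.** Now add second substrate. It reacts with starting material 11.0 times as fast as with protic impurity, so I charge its full 0.0100 M against starting material, leaving 0.0400 M free. I leave out the partner it consumes, since that step takes second substrate at 0.0144 s⁻¹ against 0.550 s⁻¹ for the step to cross product. The midway amount becomes 0.0288 M, and epsilon gets 37.6%. Partner's lifetime is one over the main constant times the sum of split concentration and starting material, here 4.85 s. That is shorter than the 80 s before beta is cooled, so beta gets the same figure, 37.6%.

**Going colder.** Decomposition has the higher activation energy, so the split concentration falls on cooling. In delta, at 5 °C, it is 0.0205 M, and the midway amount is 0.0251 M. Partner's lifetime in delta is 31.1 s, shorter than the 4.0 min allowed, so delta gets 49.5%.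

In eta, at −15 °C, the split concentration is 0.009500 M, but the main constant has dropped to 0.132 M⁻¹ s⁻¹. With the midway amount 0.0256 M, partner's lifetime in eta is 216 s, about as long as the 4.0 min allowed. I expect 32.9% of eta's partner unused, and target of 44.0%. Ranking the flasks gives delta.

**The forecast.** The forecast gives 50.8% for delta, 39.8% for beta, 46% for eta and 39.8% for epsilon, with epsilon above my figure, and it names delta, holding that “Beta finishes its chemistry before cooling”.

**The result.** Target ends at 51.2% in delta, 40.0% in beta, 46.1% in eta and 40.0% in epsilon, so delta holds the most. Eta still holds 31.8% of its partner at 4.00 min. Now take a neighbour of beta charged with 0.011 M of partner, less than the free starting material. At the split concentration of 0.0400 M, the opening share 50.0% gives target of 11.0% of the starting material charged. That neighbour ends with 11.1% target and 70.6% starting material.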